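## Analysis of the target

The target 22 is a flavonol, a 4H-chromen-4-one (rings A and C) that carries a 3,5-dihydroxy-4-methoxyphenyl group (ring B) on C2 and a hydroxyl group on C3. Ring A has a free hydroxyl group at C5, methoxy groups at C7 and C8 and a single hydrogen at C6. There is no stereocentre, so every problem is one of regiochemistry and of telling seven oxygens apart, three of them methylated and four free. The 3-hydroxy-4-pyranone enol and the electron-rich phenols are easily oxidised in base and the free polyphenol is poorly soluble, so protecting groups should fall late and under neutral conditions. The first difficulty is that the 5,7,8-pattern of ring A differs from the 5,6,7-isomer only in which of the two ortho oxygens of the ring A ketone closes ring C, so exactly one of them may be free at that moment. The second is that the C3 oxygen is hard to add late, because chalcones with a substituent at the position that becomes C5 tend to give aurones on oxidative cyclisation. The strategy rests on the chain C2–C3–C4, a 1,3-dicarbonyl unit oxidised at its central carbon C3, which an isoxazole with boron on its own C4 holds in full, the N–O bond carrying the C2 nitrogen function and the C4 oxygen and the C–B bond standing for C3–O.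

## Retrosynthetic reasoning

**22 ⇒ 21.** The last operation removes the methyl group from the C5 oxygen of 21. That oxygen is kept methylated so that it cannot compete with the C8a oxygen when ring C closes. It is the only methoxy group peri to the C4 carbonyl, so a chelating Lewis acid can single it out. The forward step must stop after one methyl group.

**21 ⇒ 19 (through 20).** Ring C is opened at O1–C2. The open form is enaminone 20, with nitrogen on C2, hydroxyl on C3 and the ketone at C4, and 20 is the N–O-cleaved form of isoxazol-4-ol 19. Cutting here and not at C4–C4a or at the bond from C2 to ring B means that no C–C bond is made late. The one hydrogenolysis that opens the N–O bond of 19 also removes all three benzyl groups, including the one on the C8a oxygen. The forward step must open the heterocycle, add the phenol to C2 and expel the amino group without isolating the oxidisable 20.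

**19 ⇒ 18.** The C3–O bond is traced back to a C3–B bond. This turns a difficult C–H oxidation into the oxidation of a bond that is already in place.

**18 ⇒ 10 + 16 (through 17).** Two bonds of the isoxazole are cut, C2–C3 and C4–O. This divides the molecule at its three-carbon bridge into a ring A half and a ring B half of similar size, and it accounts for every heteroatom on the bridge. Nitrogen and the C4 oxygen come from nitrile oxide 17, C3 and C4 from the alkyne of 10, and the C3 oxygen from the boron of 10. The forward cycloaddition must place boron on the carbon between the two aryl-bearing carbons.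

**10 ⇒ 6 + 7 (through 8 and 9).** The C(sp)–B bond is cut. Acetylide 8 from 6 attacks the boron of 7, and borate 9 loses its alkoxide on acidification.

**6 ⇒ 5.** The alkyne is a one-carbon homologue of aldehyde 5. The aldehyde is wanted anyway, because it directs the next disconnection.

**5 ⇒ 4 ⇒ 3.** The benzyl ether of 5 comes from phenol 4, and 4 from 3 by loss of the one methyl group that is both ortho to the formyl group and flanked by a second methoxy group. This is where the C8a oxygen is told apart from the C5 oxygen.

**3 ⇒ 1.** The formyl carbon is cut from the ring. The two free positions of 1 are equivalent, so only one aldehyde can form.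

**16 ⇒ 15 ⇒ 14.** The hydroximoyl chloride 16 comes from aldoxime 15 by chlorination, and 15 from aldehyde 14 by condensation.

**14 ⇒ 13 ⇒ 12 ⇒ 11.** Aldehyde 14 is reached from acid 11 by benzylation of both phenols and the carboxyl group to give 12, reduction to 13 and benzylic oxidation. Benzyl is chosen for ring B and for the C8a oxygen so that one hydrogenolysis frees them all.

## Alternatives that were turned down

Alternative 1: This route cuts C4a–C8a and O1–C2, so that rings A and C both come from a linear polyketide. The chain is stored as the pyranone methyl 2-(6-{2-[3,5-bis(benzyloxy)-4-methoxyphenyl]-2-oxoethyl}-4-oxo-4H-pyran-2-yl)acetate A2. In the forward step Mg(OMe)2 in MeOH opens A2 to the tetraketo ester methyl 9-[3,5-bis(benzyloxy)-4-methoxyphenyl]-3,5,7,9-tetraoxononanoate A3. The methylene of A3 that becomes C4a then attacks the ester carbon in a Claisen condensation, and acid closes ring C to 2-[3,5-bis(benzyloxy)-4-methoxyphenyl]-5,7-dihydroxy-4H-chromen-4-one A1.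

- In its favour: two rings of the target arise from an acyclic precursor in one operation, and the phloroglucinol pattern of ring A is set by the chain itself. On ring construction it is stronger than the chosen route, whose key step builds a ring that is not in the target.
- Against it: A1 lacks the C8 oxygen, the C3 hydroxyl and the C7 methyl group. After the key step, ring A would have to be oxidised at C8 and not at the equally activated C6, methylated at O7 and O8 but not O5, and C3 would have to be hydroxylated. The aldol mode of folding of A3 also competes with the Claisen mode.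
- Comparison: the chosen route takes ring A with all its oxygens from arene 1 and spends its key step on C2–C3–C4 with the C3 oxygen included. It is less elegant but needs far fewer selective steps after the key event.

Alternative 2: This route cuts O1–C8a, with C8a still a C–H in the diketone 2-(benzyloxy)-1-[3,5-bis(benzyloxy)-4-methoxyphenyl]-3-(2-hydroxy-4,5-dimethoxyphenyl)propane-1,3-dione A5. In the forward step, anodic oxidation of the para-methoxyphenol unit of A5 in methanol (LiClO4, graphite anode) gives the quinone monoketal 2-(benzyloxy)-1-[3,5-bis(benzyloxy)-4-methoxyphenyl]-3-(3,3,4-trimethoxy-6-oxocyclohexa-1,4-dien-1-yl)propane-1,3-dione A6. In A6 the carbon that becomes C8a is the β-position of a doubly activated enone. The enol oxygen of the diketone adds there, and loss of methanol from the ketal of A6 restores ring A, giving 3-(benzyloxy)-2-[3,5-bis(benzyloxy)-4-methoxyphenyl]-5-hydroxy-7,8-dimethoxy-4H-chromen-4-one A4.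

- In its favour: ring A of A5 carries only a 2-hydroxy-4,5-dimethoxy pattern, so no methoxy group has to be cleaved selectively at any stage. The C5 hydroxyl emerges free and the C3 oxygen is in place from the start. One hydrogenolysis of A4 would give the target, so the endgame is shorter than in the chosen route.
- Against it: the key step has no close analogy. The diketone enol, the benzyloxy methine and three benzyl ethers are oxidisable near the potential of the phenol. The solvent competes with the poorly populated enol of a 2-alkoxy-1,3-diketone for the dienone of A6, and A5 needs its own multistep assembly.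
- Comparison: the chosen route gives up the short endgame. In return each of its steps has a direct analogy, and its one selectivity question has a clear electronic answer.

Alternative 3: This route cuts C4a–C4 and C4–C3 (both to carbon monoxide) and O1–C2. In the forward step, PdCl2(PPh3)2 under CO joins 2-iodo-3,5,6-trimethoxyphenol A8, CO and 1,3-bis(benzyloxy)-5-ethynyl-2-methoxybenzene A9 in a carbonylative Sonogashira coupling. The product is the ynone 3-[3,5-bis(benzyloxy)-4-methoxyphenyl]-1-(2-hydroxy-3,4,6-trimethoxyphenyl)prop-2-yn-1-one A10. Diethylamine then closes A10 in a 6-endo mode at O1–C2 to 2-[3,5-bis(benzyloxy)-4-methoxyphenyl]-5,7,8-trimethoxy-4H-chromen-4-one A7.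

- In its favour: three simple components, a well-known reaction type, and A9 one step from aldehyde 14. In convergence and in precedent for the ring-forming event it is at least as strong as the chosen route.
- Against it: A7 has no oxygen at C3, which would have to be added afterwards by a separate C–H functionalisation of the finished flavone. A8 is a very electron-rich aryl iodide with two ortho substituents, so oxidative addition and CO insertion are slow and direct coupling without CO competes. The 5-exo closure of A10 to an aurone competes with the 6-endo mode. Making A8 as one regioisomer meets the same oxygen-differentiation problem as ring A of the chosen route.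
- Comparison: the chosen route carries the C3 oxygen as boron through the ring-forming step. It pays with two extra operations (boron oxidation, N–O cleavage).

Key step: step 11

Remark on the chemistry: compounds 1, 7 and 11 are taken as purchasable. The target has no stereocentre, so the only stereodescriptors in the route are the double-bond geometries of 15, 16 and 20.

## Route

Step 1
Reactants: 1 1,2,3,5-tetramethoxybenzene
Product: 3 2,3,4,6-tetramethoxybenzaldehyde, via aryl iminium dichlorophosphate 2 (not isolated)
Conditions: POCl3 (1.2 equiv), DMF, 0 °C to 60 °C; then ice-water, rt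
Reagents that add atoms: N,N-dimethylformamide CN(C)C=O (formyl carbon); water O (formyl oxygen)
Why: Vilsmeier–Haack formylation; the chloroiminium ion attacks one of the two equivalent free positions of 1, each ortho to two methoxy groups and para to a third, so only one aldehyde can form, and water hydrolyses iminium salt 2.

Step 2
Reactants: 3 2,3,4,6-tetramethoxybenzaldehyde
Product: 4 2-hydroxy-3,4,6-trimethoxybenzaldehyde
Conditions: AlCl3 (1.2 equiv), CH2Cl2, 0 °C to rt; then 1 M HCl
Reagents that add atoms: none
Why: Chelation-controlled Lewis-acid ether cleavage; AlCl3 bound to the formyl oxygen activates an ortho methoxy group and chloride removes its methyl. Of the two ortho groups, the one at C2 is buttressed by the C3 methoxy group, twisted out of the ring plane and therefore more basic and more strained, so it should be cleaved first. The site is to be confirmed by NOE, since in 4 the ring hydrogen lies between two methoxy groups.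

Step 3
Reactants: 4 2-hydroxy-3,4,6-trimethoxybenzaldehyde
Product: 5 2-(benzyloxy)-3,4,6-trimethoxybenzaldehyde
Conditions: BnBr (1.2 equiv), K2CO3 (2 equiv), DMF, 60 °C
Reagents that add atoms: benzyl bromide BrCc1ccccc1
Why: Williamson ether synthesis; warm DMF overcomes the hydrogen bond and the crowding of the phenol. Benzyl is chosen because it leaves in step 13 together with the ring B ethers.

Step 4
Reactants: 5 2-(benzyloxy)-3,4,6-trimethoxybenzaldehyde
Product: 6 2-(benzyloxy)-1-ethynyl-3,4,6-trimethoxybenzene
Conditions: dimethyl (1-diazo-2-oxopropyl)phosphonate (1.5 equiv), K2CO3 (2.5 equiv), MeOH–THF, 0 °C to rt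
Reagents that add atoms: dimethyl (1-diazo-2-oxopropyl)phosphonate COP(=O)(OC)C(=[N+]=[N-])C(C)=O (terminal alkyne carbon)
Why: Ohira–Bestmann (Seyferth–Gilbert) homologation; methanolysis frees the diazomethylphosphonate anion, olefination of the aldehyde gives a diazoalkene, and loss of N2 with a 1,2-hydrogen shift gives the alkyne. The aldehyde has no α-hydrogen and the benzyl ether tolerates the mild base.

Step 5
Reactants: 6 2-(benzyloxy)-1-ethynyl-3,4,6-trimethoxybenzene; 7 2-isopropoxy-4,4,5,5-tetramethyl-1,3,2-dioxaborolane
Product: 10 2-{[2-(benzyloxy)-3,4,6-trimethoxyphenyl]ethynyl}-4,4,5,5-tetramethyl-1,3,2-dioxaborolane, via lithium acetylide 8 (not isolated), via lithium alkynylborate 9 (not isolated)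
Conditions: n-BuLi (1.05 equiv), THF, −78 °C; 7 (1.1 equiv), −78 °C; HCl in Et2O (1.05 equiv), −78 °C to rt; LiCl filtered off, used crude
Reagents that add atoms: none
Why: Deprotonation of the terminal alkyne at −78 °C is faster than any ring or benzylic metalation; acetylide 8 adds to the boron of 7 to give ate complex 9, and anhydrous HCl removes isopropoxide to leave the alkynyl pinacol boronate. The product is not chromatographed because the C(sp)–B bond is hydrolytically labile.

Step 6
Reactants: 11 3,5-dihydroxy-4-methoxybenzoic acid
Product: 12 benzyl 3,5-bis(benzyloxy)-4-methoxybenzoate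
Conditions: BnBr (3.5 equiv), K2CO3 (4 equiv), DMF, 60 °C
Reagents that add atoms: benzyl bromide BrCc1ccccc1 (three benzyl groups)
Why: Williamson etherification of both phenols and alkylation of the carboxylate in one operation.

Step 7
Reactants: 12 benzyl 3,5-bis(benzyloxy)-4-methoxybenzoate
Product: 13 [3,5-bis(benzyloxy)-4-methoxyphenyl]methanol
Conditions: LiAlH4 (1.2 equiv), THF, 0 °C to rt; then H2O
Reagents that add atoms: none
Why: Hydride reduction of the ester to the primary alcohol; aryl benzyl ethers are inert to LiAlH4.

Step 8
Reactants: 13 [3,5-bis(benzyloxy)-4-methoxyphenyl]methanol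
Product: 14 3,5-bis(benzyloxy)-4-methoxybenzaldehyde
Conditions: MnO2 (activated, excess), CH2Cl2, rt
Reagents that add atoms: none
Why: Selective oxidation of a benzylic alcohol by MnO2, which stops at the aldehyde.

Step 9
Reactants: 14 3,5-bis(benzyloxy)-4-methoxybenzaldehyde
Product: 15 (E)-3,5-bis(benzyloxy)-4-methoxybenzaldehyde oxime
Conditions: NH2OH·HCl (1.3 equiv), NaOAc (1.5 equiv), EtOH–H2O, rt to 60 °C
Reagents that add atoms: hydroxylamine hydrochloride Cl.NO (supplies N–OH)
Why: Oxime condensation; the aldoxime should form as the E isomer, with hydroxyl anti to the aryl group.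

Step 10
Reactants: 15 (E)-3,5-bis(benzyloxy)-4-methoxybenzaldehyde oxime
Product: 16 (Z)-3,5-bis(benzyloxy)-N-hydroxy-4-methoxybenzimidoyl chloride
Conditions: N-chlorosuccinimide (1.05 equiv), DMF, rt, kept below 35 °C
Reagents that add atoms: N-chlorosuccinimide O=C1CCC(=O)N1Cl (chlorine)
Why: Electrophilic chlorination of the aldoxime carbon (through the C-chloro nitroso tautomer) gives the hydroximoyl chloride with unchanged geometry; the descriptor becomes Z only because chlorine outranks the aryl carbon. Mild temperature and one equivalent keep the reagent off the ring.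

Step 11
Reactants: 10 2-{[2-(benzyloxy)-3,4,6-trimethoxyphenyl]ethynyl}-4,4,5,5-tetramethyl-1,3,2-dioxaborolane; 16 (Z)-3,5-bis(benzyloxy)-N-hydroxy-4-methoxybenzimidoyl chloride
Product: 18 5-[2-(benzyloxy)-3,4,6-trimethoxyphenyl]-3-[3,5-bis(benzyloxy)-4-methoxyphenyl]-4-(4,4,5,5-tetramethyl-1,3,2-dioxaborolan-2-yl)isoxazole, via nitrile oxide 17 (not isolated)
Conditions: 16 (1.5–2 equiv, added in portions), KHCO3 (4 equiv), DME, 50 °C
Reagents that add atoms: none
Why: KHCO3 removes HCl from 16 and releases nitrile oxide 17 slowly, and 17 adds to the alkyne of 10 in a concerted, asynchronous (3+2) cycloaddition. The closest known reaction type is the addition of aryl nitrile oxides to substituted alkynyl pinacol boronates, which gives isoxazol-4-yl boronates. The isoxazole ring closes in this single suprafacial six-electron event between two molecules, C2–C3 and C4–O forming together, so no stepwise ring closure is involved and no stereocentre is formed. The selectivity needed is regiochemical, since boron must end on isoxazole C4, the future C3, between the two aryl-bearing carbons. Two features of 10 secure this: the vacant orbital on boron makes the aryl-bearing alkyne carbon the electrophilic terminus, which pairs with the oxide oxygen, and the electron-rich ring A aryl group raises the electron density at the boron-bearing carbon, which pairs with the electrophilic nitrile carbon. Sterically, the unsubstituted oxygen end of 17 also meets the more crowded, aryl-bearing carbon. Slow release of 17 from solid KHCO3 and portionwise addition of 16 hold down dimerisation of the nitrile oxide.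

Step 12
Reactants: 18 5-[2-(benzyloxy)-3,4,6-trimethoxyphenyl]-3-[3,5-bis(benzyloxy)-4-methoxyphenyl]-4-(4,4,5,5-tetramethyl-1,3,2-dioxaborolan-2-yl)isoxazole
Product: 19 5-[2-(benzyloxy)-3,4,6-trimethoxyphenyl]-3-[3,5-bis(benzyloxy)-4-methoxyphenyl]isoxazol-4-ol
Conditions: H2O2 (30% aq., 3 equiv), NaOH (1 M aq., 1.2 equiv), THF, 0 °C; then aq. NH4Cl
Reagents that add atoms: hydrogen peroxide OO (the C3 oxygen)
Why: Oxidation of a C–B bond; hydroperoxide adds to boron and the isoxazolyl group shifts from boron to oxygen. The isoxazole is substituted at both carbons next to its heteroatoms and is stable to cold dilute base.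

Step 13
Reactants: 19 5-[2-(benzyloxy)-3,4,6-trimethoxyphenyl]-3-[3,5-bis(benzyloxy)-4-methoxyphenyl]isoxazol-4-ol
Product: 21 2-(3,5-dihydroxy-4-methoxyphenyl)-3-hydroxy-5,7,8-trimethoxy-4H-chromen-4-one, via hydroxy enaminone 20 (not isolated)
Conditions: H2 (3 atm), Pd(OH)2/C, EtOAc–MeOH, rt; filtered under argon; then HCl (2 M in MeOH), 60 °C
Reagents that add atoms: none
Why: Hydrogenolysis removes the three benzyl groups and cleaves the weak N–O bond, so the isoxazole opens at neutral pH to enaminone 20. On acidification the freed C8a phenol adds to the protonated C2 (6-exo-trig on the iminium carbon) and nitrogen leaves as NH4Cl, which is the known route from 5-(2-hydroxyaryl)isoxazoles to flavones. The tautomers of 20 interconvert in acid and only closure at O1–C2 ends in an aromatic 4-pyranone.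

Step 14
Reactants: 21 2-(3,5-dihydroxy-4-methoxyphenyl)-3-hydroxy-5,7,8-trimethoxy-4H-chromen-4-one
Product: 22 2-(3,5-dihydroxy-4-methoxyphenyl)-3,5-dihydroxy-7,8-dimethoxy-4H-chromen-4-one
Conditions: BCl3 (1 M in CH2Cl2, 6 equiv), CH2Cl2, −78 °C to 0 °C; then MeOH, aq. HCl
Reagents that add atoms: none
Why: Chelation-controlled ether cleavage; boron held between the C4 carbonyl oxygen and the peri C5 methoxy oxygen forms a six-membered chelate and chloride removes that methyl group. The methoxy groups at C7, C8 and C4' lack this activation at or below 0 °C.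

## Compound list

1 | 1,2,3,5-tetramethoxybenzene | COc1cc(OC)c(OC)c(OC)c1 | starting material
2 | N-methyl-N-[(2,3,4,6-tetramethoxyphenyl)methylidene]methanaminium dichlorophosphate (formed in the flask) | COc1cc(OC)c(C=[N+](C)C)c(OC)c1OC.[O-]P(=O)(Cl)Cl | intermediate
3 | 2,3,4,6-tetramethoxybenzaldehyde | COc1cc(OC)c(C=O)c(OC)c1OC | intermediate
4 | 2-hydroxy-3,4,6-trimethoxybenzaldehyde | COc1cc(OC)c(C=O)c(O)c1OC | intermediate
5 | 2-(benzyloxy)-3,4,6-trimethoxybenzaldehyde | COc1cc(OC)c(C=O)c(OCc2ccccc2)c1OC | intermediate
6 | 2-(benzyloxy)-1-ethynyl-3,4,6-trimethoxybenzene | COc1cc(OC)c(C#C)c(OCc2ccccc2)c1OC | intermediate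
7 | 2-isopropoxy-4,4,5,5-tetramethyl-1,3,2-dioxaborolane | CC(C)OB1OC(C)(C)C(C)(C)O1 | starting material
8 | lithium [2-(benzyloxy)-3,4,6-trimethoxyphenyl]acetylide (formed in the flask) | COc1cc(OC)c(C#C[Li])c(OCc2ccccc2)c1OC | intermediate
9 | lithium {[2-(benzyloxy)-3,4,6-trimethoxyphenyl]ethynyl}(isopropoxy)(pinacolato)borate (formed in the flask) | COc1cc(OC)c(C#C[B-]2(OC(C)C)OC(C)(C)C(C)(C)O2)c(OCc2ccccc2)c1OC.[Li+] | intermediate
10 | 2-{[2-(benzyloxy)-3,4,6-trimethoxyphenyl]ethynyl}-4,4,5,5-tetramethyl-1,3,2-dioxaborolane | COc1cc(OC)c(C#CB2OC(C)(C)C(C)(C)O2)c(OCc2ccccc2)c1OC | intermediate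
11 | 3,5-dihydroxy-4-methoxybenzoic acid | COc1c(O)cc(C(=O)O)cc1O | starting material
12 | benzyl 3,5-bis(benzyloxy)-4-methoxybenzoate | COc1c(OCc2ccccc2)cc(C(=O)OCc2ccccc2)cc1OCc1ccccc1 | intermediate
13 | [3,5-bis(benzyloxy)-4-methoxyphenyl]methanol | COc1c(OCc2ccccc2)cc(CO)cc1OCc1ccccc1 | intermediate
14 | 3,5-bis(benzyloxy)-4-methoxybenzaldehyde | COc1c(OCc2ccccc2)cc(C=O)cc1OCc1ccccc1 | intermediate
15 | (E)-3,5-bis(benzyloxy)-4-methoxybenzaldehyde oxime | COc1c(OCc2ccccc2)cc(/C=N/O)cc1OCc1ccccc1 | intermediate
16 | (Z)-3,5-bis(benzyloxy)-N-hydroxy-4-methoxybenzimidoyl chloride | O/N=C(\Cl)c1cc(OCc2ccccc2)c(OC)c(OCc2ccccc2)c1 | intermediate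
17 | 3,5-bis(benzyloxy)-4-methoxybenzonitrile oxide (formed in the flask) | [O-][N+]#Cc1cc(OCc2ccccc2)c(OC)c(OCc2ccccc2)c1 | intermediate
18 | 5-[2-(benzyloxy)-3,4,6-trimethoxyphenyl]-3-[3,5-bis(benzyloxy)-4-methoxyphenyl]-4-(4,4,5,5-tetramethyl-1,3,2-dioxaborolan-2-yl)isoxazole | COc1cc(OC)c(-c2onc(-c3cc(OCc4ccccc4)c(OC)c(OCc4ccccc4)c3)c2B2OC(C)(C)C(C)(C)O2)c(OCc2ccccc2)c1OC | intermediate
19 | 5-[2-(benzyloxy)-3,4,6-trimethoxyphenyl]-3-[3,5-bis(benzyloxy)-4-methoxyphenyl]isoxazol-4-ol | COc1cc(OC)c(-c2onc(-c3cc(OCc4ccccc4)c(OC)c(OCc4ccccc4)c3)c2O)c(OCc2ccccc2)c1OC | intermediate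
20 | (2E)-3-amino-3-(3,5-dihydroxy-4-methoxyphenyl)-2-hydroxy-1-(2-hydroxy-3,4,6-trimethoxyphenyl)prop-2-en-1-one (formed in the flask; amino group cis to the ketone) | COc1cc(OC)c(C(=O)/C(O)=C(\N)c2cc(O)c(OC)c(O)c2)c(O)c1OC | intermediate
21 | 2-(3,5-dihydroxy-4-methoxyphenyl)-3-hydroxy-5,7,8-trimethoxy-4H-chromen-4-one | COc1cc(OC)c2c(=O)c(O)c(-c3cc(O)c(OC)c(O)c3)oc2c1OC | intermediate
22 | 2-(3,5-dihydroxy-4-methoxyphenyl)-3,5-dihydroxy-7,8-dimethoxy-4H-chromen-4-one | COc1cc(O)c2c(=O)c(O)c(-c3cc(O)c(OC)c(O)c3)oc2c1OC | target

## Step count and least certain steps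

Total: 14 steps. Longest linear sequence: 9 steps (steps 1–5 and 11–14; the ring B branch, steps 6–10 and 11–14, is equally long).

**Step 11 (key step).** The alkyne of 10 is shielded by two ortho substituents, so dimerisation of nitrile oxide 17 may outrun the cycloaddition. Protodeboronation of 10 in the warm bicarbonate medium, or partial loss of regiocontrol, would also cut the supply of 18. The fallback changes the way regiochemistry is set and sets out from 6. Deprotonation as in step 5 and an iodine quench should give 2-(benzyloxy)-1-(iodoethynyl)-3,4,6-trimethoxybenzene F1. Cycloaddition of F1 with 17 (from 16 and Et3N) under Cp*RuCl(cod) catalysis runs through a ruthenacycle and places the halogen of a 1-haloalkyne on isoxazole C4. It should give 5-[2-(benzyloxy)-3,4,6-trimethoxyphenyl]-3-[3,5-bis(benzyloxy)-4-methoxyphenyl]-4-iodoisoxazole F2. Iodine–magnesium exchange on F2 with i-PrMgCl·LiCl at low temperature and trapping with 7 comes back to the route at 18.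

**Step 13.** Enaminone 20 is an amino reductone. During hydrogenation or filtration it may be oxidised by traces of air, or it may ketonise at C3 and then contract to a five-membered benzofuranone or self-condense through the resulting amino ketone. The N–O bond of the crowded isoxazole may also open more slowly than the benzyl ethers fall. The fallback blocks the C3 oxygen and sets out from 19. Chloromethyl methyl ether and i-Pr2NEt should give 5-[2-(benzyloxy)-3,4,6-trimethoxyphenyl]-3-[3,5-bis(benzyloxy)-4-methoxyphenyl]-4-(methoxymethoxy)isoxazole F3. Hydrogenolysis of F3 as in step 13 then gives (2E)-3-amino-3-(3,5-dihydroxy-4-methoxyphenyl)-1-(2-hydroxy-3,4,6-trimethoxyphenyl)-2-(methoxymethoxy)prop-2-en-1-one F4, an ordinary enaminone that can be handled. HCl in methanol at 60 °C closes ring C of F4 and removes the acetal, coming back to the route at 21.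

**Step 2.** The Lewis acid may cleave the unflanked ortho methoxy group, or both ortho groups, since the small formyl group can chelate on either side. The fallback moves the demethylation to a ketone and sets out from 1. Friedel–Crafts acetylation (acetyl chloride, AlCl3, Et2O) forms 1-(2,3,4,6-tetramethoxyphenyl)ethan-1-one F5 in the flask. Its acetyl group is twisted by two ortho substituents and presses hardest on the buttressed C2 methoxy group, and the ketone is the stronger donor to aluminium. The preference for the flanked ether should therefore be stronger than in the aldehyde, giving 1-(2-hydroxy-3,4,6-trimethoxyphenyl)ethan-1-one F6. Benzylation (BnBr, K2CO3, DMF) gives 1-[2-(benzyloxy)-3,4,6-trimethoxyphenyl]ethan-1-one F7. LiN(i-Pr)2 and ClP(O)(OEt)2 give the enol phosphate 1-[2-(benzyloxy)-3,4,6-trimethoxyphenyl]ethenyl diethyl phosphate F8. Excess LiN(i-Pr)2 then eliminates phosphate from F8, and the fallback comes back to the route at 6.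

**Step 14.** A second methyl group may be lost, either the C4' methoxy group between two boron-bound phenoxides or the flanked C8 methoxy group. The reaction may also stall because the boron chelates of the polyphenol are poorly soluble. The fallback masks the hydroxyls first and sets out from 21. Acetic anhydride in pyridine should give 5-[3-(acetyloxy)-5,7,8-trimethoxy-4-oxo-4H-chromen-2-yl]-2-methoxy-1,3-phenylene diacetate F9, which is soluble and whose ring B oxygens no longer bind boron. BCl3 in CH2Cl2 then cleaves only the peri methyl group of F9 to give 5-[3-(acetyloxy)-5-hydroxy-7,8-dimethoxy-4-oxo-4H-chromen-2-yl]-2-methoxy-1,3-phenylene diacetate F10. Acidic methanolysis (HCl, MeOH) removes the acetates of F10 and comes back to the route at 22.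

## Further compounds

F1 | step 11 | 2-(benzyloxy)-1-(iodoethynyl)-3,4,6-trimethoxybenzene | COc1cc(OC)c(C#CI)c(OCc2ccccc2)c1OC
F2 | step 11 | 5-[2-(benzyloxy)-3,4,6-trimethoxyphenyl]-3-[3,5-bis(benzyloxy)-4-methoxyphenyl]-4-iodoisoxazole | COc1cc(OC)c(-c2onc(-c3cc(OCc4ccccc4)c(OC)c(OCc4ccccc4)c3)c2I)c(OCc2ccccc2)c1OC
F3 | step 13 | 5-[2-(benzyloxy)-3,4,6-trimethoxyphenyl]-3-[3,5-bis(benzyloxy)-4-methoxyphenyl]-4-(methoxymethoxy)isoxazole | COc1cc(OC)c(-c2onc(-c3cc(OCc4ccccc4)c(OC)c(OCc4ccccc4)c3)c2OCOC)c(OCc2ccccc2)c1OC
F4 | step 13 | (2E)-3-amino-3-(3,5-dihydroxy-4-methoxyphenyl)-1-(2-hydroxy-3,4,6-trimethoxyphenyl)-2-(methoxymethoxy)prop-2-en-1-one | COc1cc(OC)c(C(=O)/C(OCOC)=C(\N)c2cc(O)c(OC)c(O)c2)c(O)c1OC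
F5 | step 2 | 1-(2,3,4,6-tetramethoxyphenyl)ethan-1-one | COc1cc(OC)c(C(C)=O)c(OC)c1OC
F6 | step 2 | 1-(2-hydroxy-3,4,6-trimethoxyphenyl)ethan-1-one | COc1cc(OC)c(C(C)=O)c(O)c1OC
F7 | step 2 | 1-[2-(benzyloxy)-3,4,6-trimethoxyphenyl]ethan-1-one | COc1cc(OC)c(C(C)=O)c(OCc2ccccc2)c1OC
F8 | step 2 | 1-[2-(benzyloxy)-3,4,6-trimethoxyphenyl]ethenyl diethyl phosphate | COc1cc(OC)c(C(=C)OP(=O)(OCC)OCC)c(OCc2ccccc2)c1OC
F9 | step 14 | 5-[3-(acetyloxy)-5,7,8-trimethoxy-4-oxo-4H-chromen-2-yl]-2-methoxy-1,3-phenylene diacetate | COc1cc(OC)c2c(=O)c(OC(C)=O)c(-c3cc(OC(C)=O)c(OC)c(OC(C)=O)c3)oc2c1OC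
F10 | step 14 | 5-[3-(acetyloxy)-5-hydroxy-7,8-dimethoxy-4-oxo-4H-chromen-2-yl]-2-methoxy-1,3-phenylene diacetate | COc1cc(O)c2c(=O)c(OC(C)=O)c(-c3cc(OC(C)=O)c(OC)c(OC(C)=O)c3)oc2c1OC
A1 | alternative 1 | 2-[3,5-bis(benzyloxy)-4-methoxyphenyl]-5,7-dihydroxy-4H-chromen-4-one | Oc1cc(O)c2c(=O)cc(-c3cc(OCc4ccccc4)c(OC)c(OCc4ccccc4)c3)oc2c1
A2 | alternative 1 | methyl 2-(6-{2-[3,5-bis(benzyloxy)-4-methoxyphenyl]-2-oxoethyl}-4-oxo-4H-pyran-2-yl)acetate | COC(=O)Cc1cc(=O)cc(CC(=O)c2cc(OCc3ccccc3)c(OC)c(OCc3ccccc3)c2)o1
A3 | alternative 1 | methyl 9-[3,5-bis(benzyloxy)-4-methoxyphenyl]-3,5,7,9-tetraoxononanoate | COC(=O)CC(=O)CC(=O)CC(=O)CC(=O)c1cc(OCc2ccccc2)c(OC)c(OCc2ccccc2)c1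
A4 | alternative 2 | 3-(benzyloxy)-2-[3,5-bis(benzyloxy)-4-methoxyphenyl]-5-hydroxy-7,8-dimethoxy-4H-chromen-4-one | COc1cc(O)c2c(=O)c(OCc3ccccc3)c(-c3cc(OCc4ccccc4)c(OC)c(OCc4ccccc4)c3)oc2c1OC
A5 | alternative 2 | 2-(benzyloxy)-1-[3,5-bis(benzyloxy)-4-methoxyphenyl]-3-(2-hydroxy-4,5-dimethoxyphenyl)propane-1,3-dione | COc1cc(O)c(C(=O)C(OCc2ccccc2)C(=O)c2cc(OCc3ccccc3)c(OC)c(OCc3ccccc3)c2)cc1OC
A6 | alternative 2 | 2-(benzyloxy)-1-[3,5-bis(benzyloxy)-4-methoxyphenyl]-3-(3,3,4-trimethoxy-6-oxocyclohexa-1,4-dien-1-yl)propane-1,3-dione | COC1=CC(=O)C(C(=O)C(OCc2ccccc2)C(=O)c2cc(OCc3ccccc3)c(OC)c(OCc3ccccc3)c2)=CC1(OC)OC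
A7 | alternative 3 | 2-[3,5-bis(benzyloxy)-4-methoxyphenyl]-5,7,8-trimethoxy-4H-chromen-4-one | COc1cc(OC)c2c(=O)cc(-c3cc(OCc4ccccc4)c(OC)c(OCc4ccccc4)c3)oc2c1OC
A8 | alternative 3 | 2-iodo-3,5,6-trimethoxyphenol | COc1cc(OC)c(I)c(O)c1OC
A9 | alternative 3 | 1,3-bis(benzyloxy)-5-ethynyl-2-methoxybenzene | C#Cc1cc(OCc2ccccc2)c(OC)c(OCc2ccccc2)c1
A10 | alternative 3 | 3-[3,5-bis(benzyloxy)-4-methoxyphenyl]-1-(2-hydroxy-3,4,6-trimethoxyphenyl)prop-2-yn-1-one | COc1cc(OC)c(C(=O)C#Cc2cc(OCc3ccccc3)c(OC)c(OCc3ccccc3)c2)c(O)c1OC
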